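**Plan**

- Retrosynthesis: the B-ring sulfonate S–O bond and the 8-O–CH3 bond are cut first, then O1–C8a (key step), then C2–C3 (crossed Claisen) and C4–C4a (Friedel–Crafts).
- Forward: the B-ring ester (from methyl gentisate) and the A-ring methoxymethyl ketone (from 1,2,4-trimethoxybenzene) are joined to the open C6–C3–C6 diketone. The pyranone ring is closed last, onto the A ring.
- Enabling feature: without O1 the A ring is a 2,4,5-trimethoxyphenyl ketone whose 2- and 5-methoxy carbons (future C5 and C8) are para to each other. The anode converts this ring into an acyl-p-quinone, and its only C–H next to the acyl-bearing carbon (future C8a) is the β-carbon that the side-chain enol oxygen (future O1) attacks.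
- The cascade should deliver the 5,8-hydroquinone. The free 8-OH is then methylated (the 5-OH is chelated to C4=O), and the tosylate that kept the B ring out of the oxidation is removed last.
- Stereochemistry: the target has no stereocentre, so nothing has to be set.

Key step: step 5

Remark: the target is achiral, so "single enantiomer" needs no control; diketone 7 is drawn as its chelated enol, which is E by the CIP rules because OMe outranks the acyl carbon, and it equilibrates with the racemic diketo form.

**Route**

Step 1
Reactants: 1 methyl 2,5-dihydroxybenzoate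
Product: 2 methyl 2-hydroxy-5-[(4-methylbenzenesulfonyl)oxy]benzoate
Conditions: TsCl (1.05 equiv), Et3N (1.2 equiv), CH2Cl2, 0 °C
Reagents that add atoms: p-toluenesulfonyl chloride (Cc1ccc(cc1)S(Cl)(=O)=O)
Why: O-sulfonylation should take the free 5-OH, because the 2-OH is tied up in a hydrogen bond to the ester carbonyl and is much less nucleophilic.

Step 2
Reactants: 2 methyl 2-hydroxy-5-[(4-methylbenzenesulfonyl)oxy]benzoate
Product: 3 methyl 2-methoxy-5-[(4-methylbenzenesulfonyl)oxy]benzoate
Conditions: MeI (3 equiv), K2CO3 (2 equiv), DMF, 40 °C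
Reagents that add atoms: iodomethane (CI)
Why: Williamson O-methylation of the chelated phenol needs carbonate in DMF with excess iodomethane, conditions that the aryl sulfonate and the methyl ester tolerate.

Step 3
Reactants: 4 1,2,4-trimethoxybenzene; 5 methoxyacetyl chloride
Product: 6 2-methoxy-1-(2,4,5-trimethoxyphenyl)ethan-1-one
Conditions: SnCl4 (1.1 equiv), CH2Cl2, −20 to 0 °C; cold 1 M HCl
Reagents that add atoms: none
Why: Friedel–Crafts acylation should go to C5, the least hindered activated position (para to one methoxy group, ortho to another), and a mild Lewis acid at low temperature limits ortho-demethylation and decarbonylation of the alkoxyacetyl chloride.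

Step 4
Reactants: 6 2-methoxy-1-(2,4,5-trimethoxyphenyl)ethan-1-one; 3 methyl 2-methoxy-5-[(4-methylbenzenesulfonyl)oxy]benzoate
Product: 7 4-methoxy-3-[(1E)-1-hydroxy-2-methoxy-3-oxo-3-(2,4,5-trimethoxyphenyl)prop-1-en-1-yl]phenyl 4-methylbenzenesulfonate
Conditions: LiHMDS (2.2 equiv), THF, −78 °C; add 3; warm to 20 °C; AcOH quench
Reagents that add atoms: none
Why: Crossed Claisen condensation, in which the lithium enolate of the α-methoxy ketone adds to the non-enolisable benzoate and the product is held as its diketonate, which drives the equilibrium; a hindered amide base at low temperature should spare the aryl sulfonate.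

Step 5
Reactants: 7 4-methoxy-3-[(1E)-1-hydroxy-2-methoxy-3-oxo-3-(2,4,5-trimethoxyphenyl)prop-1-en-1-yl]phenyl 4-methylbenzenesulfonate
Product: 10 3-(5,8-dihydroxy-3,7-dimethoxy-4-oxo-4H-chromen-2-yl)-4-methoxyphenyl 4-methylbenzenesulfonate, via acylquinone 8 (not isolated), via flavone-5,8-quinone 9 (not isolated)
Conditions: graphite anode, Pt cathode, divided cell, Bu4NBF4 (0.1 M), MeCN/H2O 9:1, controlled potential at the first anodic wave of 7 (about +1.4 V vs SCE), 20 °C, about 4 F/mol; then Na2S2O4, H2O/EtOAc, 20 °C
Reagents that add atoms: water (O)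
Why: Proposed new method: the trimethoxyaryl ring, the site of lowest potential in 7, is oxidised to its radical cation, water adds at the para-related methoxy-bearing carbons (future C5 and C8) and methanol leaves, so that two electrons give acylquinone 8. In 8 the lone ring C–H carbon next to the acyl-bearing carbon is β to both the side-chain ketone and a ring carbonyl; the enol oxygen of the side chain adds to it in a 6-endo-trig oxa-Michael closure that forms O1–C8a and the pyranone ring, and tautomerisation gives hydroquinone 10, which the anode oxidises on to quinone 9 before dithionite returns it as 10. The closest known reaction types are the anodic or cerium(IV) oxidative demethylation of 1,2,4-trimethoxyarenes to methoxy-p-quinones, the conjugate addition of nucleophiles next to the acyl group of 2-acyl-1,4-benzoquinones, and the anodic catechol/1,3-dicarbonyl cascades in which an enol oxygen closes onto an electrogenerated quinone. The quinone level is chosen because in the intact trimethoxyaryl radical cation the open C–H carbon is meta to two methoxy groups and carries little positive charge, so an internal oxygen would be expected to attack a methoxy-bearing carbon (ipso substitution or spiro-cyclisation); in 8 those carbons are carbonyls whose hemiketals revert, and the C–H carbon is the best acceptor. Chemoselectivity rests on the sulfonate and acyl group, which lift the B ring far above the working potential, on the acidic aqueous medium that builds up at the anode and keeps 7 as its weakly nucleophilic keto form during the first oxidation, and on the geometry of the side chain, whose enol carbon could reach the ring only through a four-membered ring. No stereocentre is formed and quinone 9 is not oxidised further at this potential, so the charge can be passed to completion.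

Step 6
Reactants: 10 3-(5,8-dihydroxy-3,7-dimethoxy-4-oxo-4H-chromen-2-yl)-4-methoxyphenyl 4-methylbenzenesulfonate
Product: 11 3-(5-hydroxy-3,7,8-trimethoxy-4-oxo-4H-chromen-2-yl)-4-methoxyphenyl 4-methylbenzenesulfonate
Conditions: MeI (1.1 equiv), K2CO3 (1.1 equiv), acetone, 20 to 40 °C, argon
Reagents that add atoms: iodomethane (CI)
Why: Williamson methylation with one equivalent of base should take the free 8-OH, since the 5-OH is locked in the peri hydrogen bond to C4=O (the classical partial methylation of 5,8-dihydroxyflavones); argon keeps the hydroquinone from air oxidation.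

Step 7
Reactants: 11 3-(5-hydroxy-3,7,8-trimethoxy-4-oxo-4H-chromen-2-yl)-4-methoxyphenyl 4-methylbenzenesulfonate
Product: 12 5-hydroxy-2-(5-hydroxy-2-methoxyphenyl)-3,7,8-trimethoxy-4H-chromen-4-one (5,5'-dihydroxy-3,7,8,2'-tetramethoxyflavone)
Conditions: KOH (2 M aq.), 1,4-dioxane, 70 °C, argon; then 1 M HCl to pH 3
Reagents that add atoms: none
Why: Alkaline hydrolysis of the aryl sulfonate by attack of hydroxide at sulfur; the 5-phenoxide formed under the conditions makes the pyranone electron-rich and shields C2 from hydroxide, and the alcohol-free medium avoids alkyl tosylates that could re-alkylate the phenoxides.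

**Compound list**

1 | methyl 2,5-dihydroxybenzoate | COC(=O)c1cc(O)ccc1O | starting material
2 | methyl 2-hydroxy-5-[(4-methylbenzenesulfonyl)oxy]benzoate | COC(=O)c1cc(OS(=O)(=O)c2ccc(C)cc2)ccc1O | intermediate
3 | methyl 2-methoxy-5-[(4-methylbenzenesulfonyl)oxy]benzoate | COC(=O)c1cc(OS(=O)(=O)c2ccc(C)cc2)ccc1OC | intermediate
4 | 1,2,4-trimethoxybenzene | COc1ccc(OC)c(OC)c1 | starting material
5 | methoxyacetyl chloride | COCC(Cl)=O | starting material
6 | 2-methoxy-1-(2,4,5-trimethoxyphenyl)ethan-1-one | COCC(=O)c1cc(OC)c(OC)cc1OC | intermediate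
7 | 4-methoxy-3-[(1E)-1-hydroxy-2-methoxy-3-oxo-3-(2,4,5-trimethoxyphenyl)prop-1-en-1-yl]phenyl 4-methylbenzenesulfonate (chelated enol of the 2-methoxy-1,3-diketone) | COc1ccc(OS(=O)(=O)c2ccc(C)cc2)cc1/C(O)=C(\OC)C(=O)c1cc(OC)c(OC)cc1OC | intermediate
8 | 3-[2-methoxy-3-(4-methoxy-3,6-dioxocyclohexa-1,4-dien-1-yl)-3-oxopropanoyl]-4-methoxyphenyl 4-methylbenzenesulfonate (acylquinone, keto form, racemic methine) | COC1=CC(=O)C(C(=O)C(OC)C(=O)c2cc(OS(=O)(=O)c3ccc(C)cc3)ccc2OC)=CC1=O | intermediate
9 | 3-(3,7-dimethoxy-4,5,8-trioxo-5,8-dihydro-4H-chromen-2-yl)-4-methoxyphenyl 4-methylbenzenesulfonate | COC1=C(c2cc(OS(=O)(=O)c3ccc(C)cc3)ccc2OC)OC2=C(C1=O)C(=O)C=C(OC)C2=O | intermediate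
10 | 3-(5,8-dihydroxy-3,7-dimethoxy-4-oxo-4H-chromen-2-yl)-4-methoxyphenyl 4-methylbenzenesulfonate | COc1ccc(OS(=O)(=O)c2ccc(C)cc2)cc1-c1oc2c(O)c(OC)cc(O)c2c(=O)c1OC | intermediate
11 | 3-(5-hydroxy-3,7,8-trimethoxy-4-oxo-4H-chromen-2-yl)-4-methoxyphenyl 4-methylbenzenesulfonate | COc1ccc(OS(=O)(=O)c2ccc(C)cc2)cc1-c1oc2c(OC)c(OC)cc(O)c2c(=O)c1OC | intermediate
12 | 5-hydroxy-2-(5-hydroxy-2-methoxyphenyl)-3,7,8-trimethoxy-4H-chromen-4-one | COc1ccc(O)cc1-c1oc2c(OC)c(OC)cc(O)c2c(=O)c1OC | target

**Step count and risks**

Total steps: 7. Longest linear sequence: 6 steps (1 → 2 → 3 → 7 → 10 → 11 → 12, i.e. steps 1, 2, 4, 5, 6, 7); the A-ring branch adds step 3 before the convergence.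

Steps most likely to fail:

1. Step 5. The radical cation of the A ring may be intercepted by a side-chain oxygen at a methoxy-bearing carbon before water has delivered the quinone, or water may add to the acylquinone in place of the enol. Either would divert material to ring-isomeric or spiro products. The fallback uses the classical flavone construction, in which O1 is already on the A ring. It sets out from ester 3 and acid chloride 5 and returns at 11. Friedel–Crafts acylation of commercial 1,2,3,5-tetramethoxybenzene with 5 (AlCl3, CH2Cl2, 0 to 20 °C) would give 2-methoxy-1-(2,3,4,6-tetramethoxyphenyl)ethan-1-one F1. The same Lewis acid removes the methyl group of the methoxy flanked by the ketone and a second methoxy group, giving 1-(2-hydroxy-3,4,6-trimethoxyphenyl)-2-methoxyethan-1-one F2. Claisen condensation of the dilithio derivative of F2 with 3 (LiHMDS, 3.3 equiv, THF, −78 to 20 °C) would give 3-[3-(2-hydroxy-3,4,6-trimethoxyphenyl)-2-methoxy-3-oxopropanoyl]-4-methoxyphenyl 4-methylbenzenesulfonate F3. Acid cyclodehydration (AcOH, catalytic H2SO4, 60 °C) closes the pyranone through O1–C2 to 4-methoxy-3-(3,5,7,8-tetramethoxy-4-oxo-4H-chromen-2-yl)phenyl 4-methylbenzenesulfonate F4. Boron trichloride (CH2Cl2, −78 to 0 °C) then cleaves only the 5-methyl ether chelated to C4=O and gives 11.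

2. Step 4. The lithium methoxide released may cleave the aryl sulfonate, or the hindered α-alkoxy enolate may add too slowly to the electron-rich benzoate. The fallback replaces the ester condensation by C-acylation under soft enolisation, with no strong base and no alkoxide. It sets out from 3 and returns at 7. Saponification (LiOH, THF/H2O, 0 to 20 °C) would give 2-methoxy-5-[(4-methylbenzenesulfonyl)oxy]benzoic acid F5. Oxalyl chloride with catalytic DMF (CH2Cl2, 20 °C) gives 2-methoxy-5-[(4-methylbenzenesulfonyl)oxy]benzoyl chloride F6. Ketone 6 is then acylated at carbon by F6 through its magnesium enolate (MgBr2·OEt2, i-Pr2NEt, CH2Cl2, 20 °C), where chelation by the α-methoxy group favours enolisation, to give 7.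

3. Step 3. The Lewis-acid-activated alkoxyacetyl chloride may lose carbon monoxide and alkylate the arene, and the methoxy group ortho to the new ketone may be cleaved. The fallback builds the same ketone from an aryl anion and an amide. It sets out from 4 and 5 and returns at 6. Bromination of 4 (NBS, MeCN, 0 °C) goes to the same most activated position and gives 1-bromo-2,4,5-trimethoxybenzene F7. Acid chloride 5 with N,O-dimethylhydroxylamine hydrochloride (Et3N, CH2Cl2, 0 °C) gives N,2-dimethoxy-N-methylacetamide F8. Bromine–lithium exchange on F7 (n-BuLi, THF, −78 °C) gives (2,4,5-trimethoxyphenyl)lithium F9, which adds once to the Weinreb amide F8 and releases 6 on aqueous NH4Cl work-up.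

Further compounds
F1 | step 5 | 2-methoxy-1-(2,3,4,6-tetramethoxyphenyl)ethan-1-one | COCC(=O)c1c(OC)c(OC)c(OC)cc1OC
F2 | step 5 | 1-(2-hydroxy-3,4,6-trimethoxyphenyl)-2-methoxyethan-1-one | COCC(=O)c1c(O)c(OC)c(OC)cc1OC
F3 | step 5 | 3-[3-(2-hydroxy-3,4,6-trimethoxyphenyl)-2-methoxy-3-oxopropanoyl]-4-methoxyphenyl 4-methylbenzenesulfonate | COc1ccc(OS(=O)(=O)c2ccc(C)cc2)cc1C(=O)C(OC)C(=O)c1c(O)c(OC)c(OC)cc1OC
F4 | step 5 | 4-methoxy-3-(3,5,7,8-tetramethoxy-4-oxo-4H-chromen-2-yl)phenyl 4-methylbenzenesulfonate | COc1ccc(OS(=O)(=O)c2ccc(C)cc2)cc1-c1oc2c(OC)c(OC)cc(OC)c2c(=O)c1OC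
F5 | step 4 | 2-methoxy-5-[(4-methylbenzenesulfonyl)oxy]benzoic acid | COc1ccc(OS(=O)(=O)c2ccc(C)cc2)cc1C(=O)O
F6 | step 4 | 2-methoxy-5-[(4-methylbenzenesulfonyl)oxy]benzoyl chloride | COc1ccc(OS(=O)(=O)c2ccc(C)cc2)cc1C(Cl)=O
F7 | step 3 | 1-bromo-2,4,5-trimethoxybenzene | Brc1cc(OC)c(OC)cc1OC
F8 | step 3 | N,2-dimethoxy-N-methylacetamide | COCC(=O)N(C)OC
F9 | step 3 | (2,4,5-trimethoxyphenyl)lithium | [Li]c1cc(OC)c(OC)cc1OC
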